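**Plan**

- Chain numbering: C1' (ArO–CH2), C2'–C3' (oxirane, CH3 on C3'), C4'H2, C5' (lactone O–CH), C6'H2, C7' (C(OH)CH3), C8' (lactone C=O).
- Retrosynthesis cuts ArO–C1' (Mitsunobu), the oxirane (epoxidation of a Z-allylic alcohol), C4'–C3' (sp3–sp2 coupling), C7'–CH3 (enolate methylation) and, as the key cut, both C8'–C7' and O–C5' of the butyrolactone, which sets CO2 free.
- Enabling feature: in the butyrolactone the ring O–C8'(=O) unit is one CO2 molecule bridging C7', which bears an oxygen and can serve as an α-alkoxy carbanion, and C5', a carbinol-type carbon that a carboxylate oxygen can enter by SN2.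
- Forward: a chiral-pool C4 triol unit becomes an α-alkoxystannane; the key step closes the butyrolactone (first ring); methylation, deprotection and iodination follow; the Z-alkenyl arm is coupled on, the oxirane (second ring) is formed and the bought coumarin is attached last.
- Stereochemistry: C5' from (S)-1,2,4-butanetriol with one Mitsunobu inversion; C7' by methylation of the lactone enolate anti to the C5' substituent (the C7' epimers, written RS until then, converge); Z geometry from trans-hydroalumination/iodination; C2'/C3' from L-(+)-tartrate-controlled epoxidation.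

Key step: step 5

Remark: compounds 3 to 9 are deliberately carried as epimer mixtures at C7'; step 6 passes through the planar enolate and sets this center.

**Step 1**
Reactants: 1 (S)-2-(2,2-dimethyl-1,3-dioxolan-4-yl)ethan-1-ol
Product: 2 (S)-2-(2,2-dimethyl-1,3-dioxolan-4-yl)acetaldehyde
Conditions: TEMPO (10 mol %), PhI(OAc)2 (1.1 equiv), CH2Cl2, rt
Reagents that add atoms: none
Why: oxoammonium (TEMPO) oxidation of a primary alcohol should stop at the aldehyde, and the near-neutral medium should leave the acetonide and the C5' center (not α to the carbonyl) untouched.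

**Step 2**
Reactants: 2 (S)-2-(2,2-dimethyl-1,3-dioxolan-4-yl)acetaldehyde
Product: 4 tributyl{(1RS)-2-[(4S)-2,2-dimethyl-1,3-dioxolan-4-yl]-1-(methoxymethoxy)ethyl}stannane, via α-hydroxystannane 3 (not isolated)
Conditions: Bu3SnH, LDA, THF, 0 °C (gives Bu3SnLi); then 2, −78 °C; aq NH4Cl; then MOMCl, i-Pr2NEt, CH2Cl2, 0 °C to rt
Reagents that add atoms: tributylstannyllithium [Li][Sn](CCCC)(CCCC)CCCC; chloromethyl methyl ether COCCl
Why: 1,2-addition of a stannyl anion to the aldehyde followed by immediate acetalisation of the labile α-hydroxystannane is the standard entry to α-alkoxystannanes; the new C7' center forms as an epimer mixture on purpose.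

**Step 3**
Reactants: 4 tributyl{(1RS)-2-[(4S)-2,2-dimethyl-1,3-dioxolan-4-yl]-1-(methoxymethoxy)ethyl}stannane
Product: 5 (2S,4RS)-4-(methoxymethoxy)-4-(tributylstannyl)butane-1,2-diol
Conditions: AcOH/H2O/THF (3:1:1), 40 °C
Reagents that add atoms: none
Why: acid-catalysed acetonide hydrolysis should spare the MOM acetal and the C–Sn bond under aqueous acetic acid, and C5' is not involved.

**Step 4**
Reactants: 5 (2S,4RS)-4-(methoxymethoxy)-4-(tributylstannyl)butane-1,2-diol
Product: 6 (2S,4RS)-4-(methoxymethoxy)-4-(tributylstannyl)-1-(trityloxy)butan-2-ol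
Conditions: TrCl (1.1 equiv), Et3N, DMAP (cat.), CH2Cl2, rt
Reagents that add atoms: trityl chloride ClC(c1ccccc1)(c1ccccc1)c1ccccc1
Why: tritylation is selective for the primary hydroxyl, leaves the C5' carbinol free for the key step and installs the bulky group that later steers the methylation.

**Step 5**
Reactants: 6 (2S,4RS)-4-(methoxymethoxy)-4-(tributylstannyl)-1-(trityloxy)butan-2-ol
Product: 9 (3RS,5R)-3-(methoxymethoxy)-5-[(trityloxy)methyl]oxolan-2-one, via dilithio alkoxide 7 (not isolated), via hydroxy acid 8 (not isolated)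
Conditions: n-BuLi (2.2 equiv), THF, −78 °C, 15 min; CO2 (dry gas), −78 to 0 °C; aq HCl to pH 4, 0 °C, extraction; then PPh3, DIAD, THF, 0 °C to rt
Reagents that add atoms: carbon dioxide O=C=O
Why: The first equivalent of n-BuLi deprotonates the C5' hydroxyl and the second effects tin–lithium exchange to the MOM-chelated α-alkoxy organolithium 7, which adds to CO2 and forms the C8'–C7' bond (hydroxy acid 8 after mild acidification); PPh3/DIAD then turn the C5' hydroxyl into an alkoxyphosphonium leaving group that one carboxylate oxygen displaces, forming the O–C5' bond. The closest known reaction types are the transmetalation–carboxylation of α-alkoxystannanes and the Mitsunobu lactonization of γ-hydroxy acids. The lactone ring closes 5-exo-tet by intramolecular SN2 at C5'. C5' becomes R by inversion of the S carbinol taken from (S)-1,2,4-butanetriol, whereas C7' is formed with retention from the epimeric stannane and stays a mixture that step 6 resolves. The step needs invertive O-alkylation to outrun retentive acyl transfer (acyloxyphosphonium path or acid-catalysed self-lactonization of 8) and needs the organolithium to be trapped before it decomposes; the cold pH 4 work-up with immediate use of 8, the unhindered secondary alcohol, the fairly acidic α-alkoxy acid and the chelated organolithium at −78 °C should secure this. Both oxygens of the lactone O–C(=O) unit thus come from CO2, and the original C5' oxygen leaves as phosphine oxide.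

**Step 6**
Reactants: 9 (3RS,5R)-3-(methoxymethoxy)-5-[(trityloxy)methyl]oxolan-2-one
Product: 11 (3R,5R)-3-(methoxymethoxy)-3-methyl-5-[(trityloxy)methyl]oxolan-2-one, via lithium enolate 10 (not isolated)
Conditions: LDA (1.2 equiv), THF, −78 °C; MeI (3 equiv), −78 to −40 °C
Reagents that add atoms: iodomethane CI
Why: in this enolate alkylation of a γ-substituted butyrolactone both C7' epimers give the same planar enolate and iodomethane should enter anti to the CH2OTr group on C5', so that CH3 ends trans and the oxygen cis to the C5' substituent (7'R).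

**Step 7**
Reactants: 11 (3R,5R)-3-(methoxymethoxy)-3-methyl-5-[(trityloxy)methyl]oxolan-2-one
Product: 12 (3R,5R)-3-hydroxy-5-(hydroxymethyl)-3-methyloxolan-2-one
Conditions: HCl (1 M) in MeOH, 40 °C
Reagents that add atoms: none
Why: acid-catalysed methanolysis removes the trityl ether and the MOM acetal together, while the γ-lactone (favoured over the δ-isomer) and the tertiary alcohol, which cannot ionise next to the carbonyl, should survive.

**Step 8**
Reactants: 12 (3R,5R)-3-hydroxy-5-(hydroxymethyl)-3-methyloxolan-2-one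
Product: 13 (3R,5R)-3-hydroxy-5-(iodomethyl)-3-methyloxolan-2-one
Conditions: PPh3, I2, imidazole, THF, 0 °C to rt
Reagents that add atoms: iodine [I][I]
Why: the Appel iodination proceeds through an alkoxyphosphonium ion that only the primary hydroxyl can form readily, the hindered tertiary α-hydroxyl staying free.

**Step 9**
Reactants: 14 but-2-yn-1-ol
Product: 16 (Z)-3-iodobut-2-en-1-ol, via cyclic alkenylaluminate 15 (not isolated)
Conditions: NaAlH2(OCH2CH2OMe)2 (Red-Al, 1.3 equiv), THF, 0 °C; then I2, −78 to 0 °C; aq KNaC4H4O6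
Reagents that add atoms: iodine [I][I]
Why: hydroxyl-directed trans-hydroalumination places aluminium on C3' in a five-membered alkoxyaluminate, and iodinolysis with retention gives the Z iodide with iodine cis to CH2OH.

**Step 10**
Reactants: 13 (3R,5R)-3-hydroxy-5-(iodomethyl)-3-methyloxolan-2-one; 16 (Z)-3-iodobut-2-en-1-ol
Product: 17 (3R,5S)-3-hydroxy-5-[(2Z)-4-hydroxy-2-methylbut-2-en-1-yl]-3-methyloxolan-2-one
Conditions: NiBr2(dme) (10 mol %; dme = 1,2-dimethoxyethane), 4,4'-di-tert-butyl-2,2'-bipyridine (10 mol %), Mn powder (2 equiv), NaI (0.25 equiv), DMA, rt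
Reagents that add atoms: none
Why: in this nickel-catalysed reductive cross-electrophile coupling zerovalent nickel inserts into the C(sp2)–I bond with retention of the Z geometry, the primary alkyl iodide enters as a radical and reductive elimination forms C4'–C3', while free hydroxyls and the lactone are tolerated because no base or preformed organometal is present (the C5 descriptor changes to S only through the priority rules).

**Step 11**
Reactants: 17 (3R,5S)-3-hydroxy-5-[(2Z)-4-hydroxy-2-methylbut-2-en-1-yl]-3-methyloxolan-2-one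
Product: 18 (3R,5R)-3-hydroxy-5-{[(2R,3S)-3-(hydroxymethyl)-2-methyloxiran-2-yl]methyl}-3-methyloxolan-2-one
Conditions: Ti(OiPr)4 (0.5 equiv), L-(+)-diethyl tartrate (0.6 equiv), t-BuOOH (2 equiv, in decane), 4 Å molecular sieves, CH2Cl2, −20 °C
Reagents that add atoms: tert-butyl hydroperoxide CC(C)(C)OO
Why: in the Sharpless asymmetric epoxidation the L-(+)-tartrate titanium complex should deliver oxygen under reagent control to the face that gives the (2'S,3'R)-oxirane (the sense known for nerol), the cis relation of C1' and C4' following from the Z alkene.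

**Step 12**
Reactants: 18 (3R,5R)-3-hydroxy-5-{[(2R,3S)-3-(hydroxymethyl)-2-methyloxiran-2-yl]methyl}-3-methyloxolan-2-one; 19 umbelliferone (7-hydroxy-2H-chromen-2-one)
Product: 20 7-{[(2S,3R)-3-{[(2R,4R)-4-hydroxy-4-methyl-5-oxooxolan-2-yl]methyl}-3-methyloxiran-2-yl]methoxy}-2H-chromen-2-one
Conditions: PPh3, DIAD, THF, 0 °C to rt
Reagents that add atoms: none
Why: Mitsunobu etherification of the primary epoxy alcohol with the acidic phenol runs under neutral conditions, so no stereocenter is touched, the tertiary alcohol is inert and the oxirane should not be opened.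

**Compound list**

1 | (S)-2-(2,2-dimethyl-1,3-dioxolan-4-yl)ethan-1-ol | OCC[C@H]1COC(C)(C)O1 | starting material
2 | (S)-2-(2,2-dimethyl-1,3-dioxolan-4-yl)acetaldehyde | O=CC[C@H]1COC(C)(C)O1 | intermediate
3 | (1RS)-2-[(4S)-2,2-dimethyl-1,3-dioxolan-4-yl]-1-(tributylstannyl)ethan-1-ol | CCCC[Sn](CCCC)(CCCC)C(O)C[C@H]1COC(C)(C)O1 | intermediate (not isolated)
4 | tributyl{(1RS)-2-[(4S)-2,2-dimethyl-1,3-dioxolan-4-yl]-1-(methoxymethoxy)ethyl}stannane | CCCC[Sn](CCCC)(CCCC)C(OCOC)C[C@H]1COC(C)(C)O1 | intermediate
5 | (2S,4RS)-4-(methoxymethoxy)-4-(tributylstannyl)butane-1,2-diol | CCCC[Sn](CCCC)(CCCC)C(OCOC)C[C@H](O)CO | intermediate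
6 | (2S,4RS)-4-(methoxymethoxy)-4-(tributylstannyl)-1-(trityloxy)butan-2-ol | CCCC[Sn](CCCC)(CCCC)C(OCOC)C[C@H](O)COC(c1ccccc1)(c1ccccc1)c1ccccc1 | intermediate
7 | lithium (2S,4RS)-4-lithio-4-(methoxymethoxy)-1-(trityloxy)butan-2-olate | [Li]C(OCOC)C[C@H](O[Li])COC(c1ccccc1)(c1ccccc1)c1ccccc1 | intermediate (not isolated)
8 | (2RS,4S)-4-hydroxy-2-(methoxymethoxy)-5-(trityloxy)pentanoic acid | OC(=O)C(OCOC)C[C@H](O)COC(c1ccccc1)(c1ccccc1)c1ccccc1 | intermediate (not isolated)
9 | (3RS,5R)-3-(methoxymethoxy)-5-[(trityloxy)methyl]oxolan-2-one | C(OC(c2ccccc2)(c2ccccc2)c2ccccc2)[C@H]1CC(OCOC)C(=O)O1 | intermediate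
10 | lithium (5R)-3-(methoxymethoxy)-5-[(trityloxy)methyl]-4,5-dihydrofuran-2-olate | C(OC(c2ccccc2)(c2ccccc2)c2ccccc2)[C@H]1CC(OCOC)=C(O[Li])O1 | intermediate (not isolated)
11 | (3R,5R)-3-(methoxymethoxy)-3-methyl-5-[(trityloxy)methyl]oxolan-2-one | C(OC(c2ccccc2)(c2ccccc2)c2ccccc2)[C@H]1C[C@@](C)(OCOC)C(=O)O1 | intermediate
12 | (3R,5R)-3-hydroxy-5-(hydroxymethyl)-3-methyloxolan-2-one | OC[C@H]1C[C@@](C)(O)C(=O)O1 | intermediate
13 | (3R,5R)-3-hydroxy-5-(iodomethyl)-3-methyloxolan-2-one | IC[C@H]1C[C@@](C)(O)C(=O)O1 | intermediate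
14 | but-2-yn-1-ol | CC#CCO | starting material
15 | sodium 2,2-bis(2-methoxyethoxy)-3-methyl-2,5-dihydro-1,2-oxaaluminol-2-uide | [Na+].CC1=CCO[Al-]1(OCCOC)OCCOC | intermediate (not isolated)
16 | (Z)-3-iodobut-2-en-1-ol | C/C(I)=C/CO | intermediate
17 | (3R,5S)-3-hydroxy-5-[(2Z)-4-hydroxy-2-methylbut-2-en-1-yl]-3-methyloxolan-2-one | OC/C=C(C)\C[C@H]1C[C@@](C)(O)C(=O)O1 | intermediate
18 | (3R,5R)-3-hydroxy-5-{[(2R,3S)-3-(hydroxymethyl)-2-methyloxiran-2-yl]methyl}-3-methyloxolan-2-one | C[C@]1(C[C@H]2C[C@@](C)(O)C(=O)O2)O[C@H]1CO | intermediate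
19 | umbelliferone (7-hydroxy-2H-chromen-2-one) | O=c1ccc2ccc(O)cc2o1 | starting material
20 | 7-{[(2S,3R)-3-{[(2R,4R)-4-hydroxy-4-methyl-5-oxooxolan-2-yl]methyl}-3-methyloxiran-2-yl]methoxy}-2H-chromen-2-one | C[C@]1(C[C@H]2C[C@@](C)(O)C(=O)O2)O[C@H]1COc1ccc2ccc(=O)oc2c1 | target

**Step count and risks**

Total step count: 12. Longest linear sequence: 11 steps (steps 1 to 8, then 10 to 12, from compound 1); step 9 is the one-step branch.

Steps most likely to fail:

Step 5. The ring could close with retention instead of inversion, by acyl transfer through an acyloxyphosphonium ion or by acid-catalysed self-lactonization of 8 before it is activated; this would give the C5' epimer. The organolithium could also be protonated before it meets CO2. The fallback takes the inversion out of the Mitsunobu stage and lets an epoxide deliver it. It sets out from 5: the primary hydroxyl is tosylated (TsCl, Et3N, Bu2SnO cat., CH2Cl2) to (2S,4RS)-2-hydroxy-4-(methoxymethoxy)-4-(tributylstannyl)butyl 4-methylbenzenesulfonate F1, and K2CO3 in MeOH closes the terminal epoxide tributyl{(1RS)-1-(methoxymethoxy)-2-[(2S)-oxiran-2-yl]ethyl}stannane F2 with C5' retained. Brief tin–lithium exchange (n-BuLi, 1.05 equiv, THF, −78 °C, 5 min) gives {(1RS)-1-(methoxymethoxy)-2-[(2S)-oxiran-2-yl]ethyl}lithium F3, which is carboxylated at once to (2RS)-2-(methoxymethoxy)-3-[(2S)-oxiran-2-yl]propanoic acid F4. On acidification (camphorsulfonic acid, CH2Cl2) this γ,δ-epoxy acid should close 5-exo with inversion at C5' to (3RS,5R)-5-(hydroxymethyl)-3-(methoxymethoxy)oxolan-2-one F5. Tritylation (TrCl, Et3N, DMAP) comes back to 9.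

Step 10. Either iodide could dimerise reductively, the Z geometry could be lost at the alkenylnickel stage, or the carboxylate could be expelled by reductive β-elimination with opening of the lactone. The fallback replaces the reductive coupling by an SN2 displacement with a preformed alkenylcopper reagent and sets out from 13 and 16. The tertiary hydroxyl of 13 is silylated (Me3SiOTf, 2,6-lutidine, CH2Cl2, −78 °C) to (3R,5R)-5-(iodomethyl)-3-methyl-3-[(trimethylsilyl)oxy]oxolan-2-one F6, and 16 is silylated (t-BuMe2SiCl, imidazole, DMF) to (Z)-tert-butyl[(3-iodobut-2-en-1-yl)oxy]dimethylsilane F7. Iodine–lithium exchange (t-BuLi, 2 equiv, Et2O, −78 °C) gives (E)-{4-[(tert-butyldimethylsilyl)oxy]but-2-en-2-yl}lithium F8 with retention, and CuI (0.5 equiv) turns it into lithium bis{(Z)-4-[(tert-butyldimethylsilyl)oxy]but-2-en-2-yl}cuprate F9. The cuprate should displace the primary iodide of F6 (THF, −78 to −20 °C) to give (3R,5S)-5-[(2Z)-4-{[tert-butyl(dimethyl)silyl]oxy}-2-methylbut-2-en-1-yl]-3-methyl-3-[(trimethylsilyl)oxy]oxolan-2-one F10. Bu4NF in THF removes both silyl groups and comes back to 17.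

Step 11. Turnover could be slow and face selectivity poor, because the α-hydroxy lactone can chelate titanium in competition with the tartrate and Z-allylic alcohols are the slow substrate class of this epoxidation. The fallback inverts the order of the last two steps so that no free allylic hydroxyl is needed for the oxygen transfer. It sets out from 17: Mitsunobu etherification with 19 (PPh3, DIAD, THF) gives 7-{[(2Z)-4-[(2S,4R)-4-hydroxy-4-methyl-5-oxooxolan-2-yl]-3-methylbut-2-en-1-yl]oxy}-2H-chromen-2-one F11. The trisubstituted Z alkene of F11 is then epoxidised by Shi epoxidation with the enantiomer of the fructose-derived ketone catalyst (made from L-sorbose; KHSO5, K2CO3, MeCN/dimethoxymethane/buffer, 0 °C). The spiro transition-state model assigns this catalyst enantiomer to the required alkene face, and the electron-poor coumarin double bond should not react; this comes back to 20.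

**Further compounds**

F1 | step 5 | (2S,4RS)-2-hydroxy-4-(methoxymethoxy)-4-(tributylstannyl)butyl 4-methylbenzenesulfonate | CCCC[Sn](CCCC)(CCCC)C(OCOC)C[C@H](O)COS(=O)(=O)c1ccc(C)cc1
F2 | step 5 | tributyl{(1RS)-1-(methoxymethoxy)-2-[(2S)-oxiran-2-yl]ethyl}stannane | CCCC[Sn](CCCC)(CCCC)C(OCOC)C[C@H]1CO1
F3 | step 5 | {(1RS)-1-(methoxymethoxy)-2-[(2S)-oxiran-2-yl]ethyl}lithium | [Li]C(OCOC)C[C@H]1CO1
F4 | step 5 | (2RS)-2-(methoxymethoxy)-3-[(2S)-oxiran-2-yl]propanoic acid | OC(=O)C(OCOC)C[C@H]1CO1
F5 | step 5 | (3RS,5R)-5-(hydroxymethyl)-3-(methoxymethoxy)oxolan-2-one | OC[C@H]1CC(OCOC)C(=O)O1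
F6 | step 10 | (3R,5R)-5-(iodomethyl)-3-methyl-3-[(trimethylsilyl)oxy]oxolan-2-one | IC[C@H]1C[C@@](C)(O[Si](C)(C)C)C(=O)O1
F7 | step 10 | (Z)-tert-butyl[(3-iodobut-2-en-1-yl)oxy]dimethylsilane | C/C(I)=C/CO[Si](C)(C)C(C)(C)C
F8 | step 10 | (E)-{4-[(tert-butyldimethylsilyl)oxy]but-2-en-2-yl}lithium | C/C([Li])=C/CO[Si](C)(C)C(C)(C)C
F9 | step 10 | lithium bis{(Z)-4-[(tert-butyldimethylsilyl)oxy]but-2-en-2-yl}cuprate | [Li+].C/C(=C/CO[Si](C)(C)C(C)(C)C)[Cu-]C(\C)=C/CO[Si](C)(C)C(C)(C)C
F10 | step 10 | (3R,5S)-5-[(2Z)-4-{[tert-butyl(dimethyl)silyl]oxy}-2-methylbut-2-en-1-yl]-3-methyl-3-[(trimethylsilyl)oxy]oxolan-2-one | CC(C)(C)[Si](C)(C)OC/C=C(C)\C[C@H]1C[C@@](C)(O[Si](C)(C)C)C(=O)O1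
F11 | step 11 | 7-{[(2Z)-4-[(2S,4R)-4-hydroxy-4-methyl-5-oxooxolan-2-yl]-3-methylbut-2-en-1-yl]oxy}-2H-chromen-2-one | O=c1ccc2ccc(OC/C=C(C)\C[C@H]3C[C@@](C)(O)C(=O)O3)cc2o1
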